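**Retrosynthetic overview**

- Feature: in ring A, C8a carries the ring oxygen O1 and its neighbour C4a carries the C4 carbonyl, with the C5 oxygen on the other side of C4a. A carboxylic acid adding across a 3-alkoxybenzyne leaves exactly this ortho oxygen/acyl pair in this orientation.
- Key disconnection: O1–C8a and C4–C4a (aryne insertion into the acid C–O bond) plus O1–C2 (oxa-Michael), leading back to silyl triflate 9 and α-methoxycinnamic acid 16. Rings A and B are bought; ring C is the only ring made (step 8, as a flavanone).
- Fragment 9 comes from phloroglucinol (bis-MOM ether, carbamate, directed ortho-silylation, decarbamoylation/triflation). Fragment 16 comes from 4-hydroxybenzaldehyde (prenylation, condensation with methyl methoxyacetate, saponification).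
- End game: selenenylation at C3 and selenoxide elimination turn ring C into the 4-pyranone; both MOM ethers are then removed without Brønsted acid so that the aryl prenyl ether survives.

Key step: step 8

Remark: compounds with a saturated ring C (19 to 22, F4) are racemic and drawn as one enantiomer, and 14 is a diastereomer mixture; the target has no stereocentre.

**Route**

Step 1
Reactants: 1 phloroglucinol
Product: 2 3,5-bis(methoxymethoxy)phenol
Conditions: MOMCl (2.0 equiv), i-Pr2NEt (2.2 equiv), DMF, 0 °C → rt; chromatography
Reagents that add atoms: chloromethyl methyl ether (MOMCl), COCCl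
Why: Williamson-type O-alkylation of the phenoxide by the α-chloro ether; the three hydroxyls are equivalent, so two equivalents should make the bis-ether the main component of a statistical mixture from which the mono- and tris-ethers are separated.

Step 2
Reactants: 2 3,5-bis(methoxymethoxy)phenol
Product: 3 3,5-bis(methoxymethoxy)phenyl N-isopropylcarbamate
Conditions: i-PrNCO (1.5 equiv), Et3N (cat.), CH2Cl2, rt
Reagents that add atoms: isopropyl isocyanate, CC(C)N=C=O
Why: Amine-catalysed addition of the phenol to the isocyanate (carbamoylation) should be clean and installs a removable ortho-directing group.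

Step 3
Reactants: 3 3,5-bis(methoxymethoxy)phenyl N-isopropylcarbamate
Product: 7 3,5-bis(methoxymethoxy)-2-(trimethylsilyl)phenyl N-isopropylcarbamate, via N-silyl carbamate 4 (not isolated), via aryllithium 5 (not isolated), via N-silyl C-silyl carbamate 6 (not isolated)
Conditions: TBSOTf (1.05 equiv), TMEDA, Et2O, 0 °C → rt; n-BuLi (2.2 equiv), TMEDA, −78 °C; TMSCl, −78 °C → rt; cold aq. NaHSO4
Reagents that add atoms: chlorotrimethylsilane, C[Si](C)(C)Cl
Why: Directed ortho-metalation: in situ N-silylation blocks loss of isocyanate from the carbamate anion, the carbamate reinforced by the neighbouring MOM ether should direct lithiation to C2 between the two groups, TMSCl traps the aryllithium, and the N–Si bond is hydrolysed on work-up.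

Step 4
Reactants: 7 3,5-bis(methoxymethoxy)-2-(trimethylsilyl)phenyl N-isopropylcarbamate
Product: 9 3,5-bis(methoxymethoxy)-2-(trimethylsilyl)phenyl trifluoromethanesulfonate, via ortho-silyl phenol 8 (not isolated)
Conditions: DBU, Et2NH, MeCN, 40 °C; then PhNTf2, rt
Reagents that add atoms: N-phenylbis(trifluoromethanesulfonimide), O=S(=O)(N(c1ccccc1)S(=O)(=O)C(F)(F)F)C(F)(F)F
Why: E1cB cleavage of the N–H carbamate releases isopropyl isocyanate (captured by Et2NH as a urea) and the ortho-silyl phenoxide, which is O-triflated in the same pot.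

Step 5
Reactants: 10 4-hydroxybenzaldehyde; 11 prenyl bromide
Product: 12 4-(3-methylbut-2-enyloxy)benzaldehyde
Conditions: K2CO3, acetone, reflux
Reagents that add atoms: none
Why: Williamson ether synthesis; SN2 attack of the phenoxide on the primary allylic bromide should give the O-prenyl ether.

Step 6
Reactants: 12 4-(3-methylbut-2-enyloxy)benzaldehyde; 13 methyl methoxyacetate
Product: 15 methyl (Z)-2-methoxy-3-[4-(3-methylbut-2-enyloxy)phenyl]prop-2-enoate, via aldol adduct 14 (not isolated)
Conditions: 13 (3 equiv), NaOMe (2 equiv), MeOH, 0 °C → 65 °C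
Reagents that add atoms: none
Why: Claisen–Schmidt-type aldol condensation of the ester enolate with the non-enolisable aldehyde, followed by E1cB dehydration under equilibrating alkoxide conditions, should give the thermodynamically preferred Z alkene (aryl trans to the ester).

Step 7
Reactants: 15 methyl (Z)-2-methoxy-3-[4-(3-methylbut-2-enyloxy)phenyl]prop-2-enoate
Product: 16 (Z)-2-methoxy-3-[4-(3-methylbut-2-enyloxy)phenyl]prop-2-enoic acid
Conditions: LiOH, THF/MeOH/H2O, rt; then 1 M HCl to pH 3, 0 °C
Reagents that add atoms: lithium hydroxide, [Li+].[OH-]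
Why: Ester saponification by acyl–oxygen cleavage; brief cold acidification should leave the enol ether and the prenyl ether untouched.

Step 8
Reactants: 9 3,5-bis(methoxymethoxy)-2-(trimethylsilyl)phenyl trifluoromethanesulfonate; 16 (Z)-2-methoxy-3-[4-(3-methylbut-2-enyloxy)phenyl]prop-2-enoic acid
Product: 19 trans-3-methoxy-5,7-bis(methoxymethoxy)-2-[4-(3-methylbut-2-enyloxy)phenyl]chroman-4-one (racemic), via 3,5-bis(methoxymethoxy)benzyne 17 (not isolated), via ortho-acyl phenoxide 18 (not isolated)
Conditions: 9 (1.5 equiv), CsF (4 equiv), THF, 125 °C (sealed tube); aq. NH4Cl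
Reagents that add atoms: none
Why: Fluoride attacks silicon of 9 and triflate leaves to give aryne 17; the caesium carboxylate of 16 adds to the aryne carbon remote from the flanking MOM-oxy group, and the aryl anion so formed attacks the neighbouring acyl carbon through a four-membered alkoxide that opens to the ortho-acyl phenoxide 18, a net insertion into the acyl C–O bond equivalent to an anionic ortho-Fries shift. The closest known reaction type is the aryne insertion into carboxylic acid C–O bonds that gives ortho-hydroxyaryl ketones and, from α,β-unsaturated acids, 4-chromanones. Ring C closes by 6-endo-trig oxa-Michael addition of the phenoxide to the α-methoxy enone. C2 is set in this reversible conjugate addition and C3 by protonation of the resulting enolate; both can equilibrate, so the trans isomer with aryl and methoxy equatorial should prevail as a racemate, and both centres are removed in step 10. The step needs attack of the oxygen nucleophile at the aryne carbon that becomes C8a and an acyl shift faster than protonation of the aryl anion: the inductive pull and ring distortion caused by the C–O bond next to the triple bond direct the nucleophile to the remote carbon, so that the carbanion develops ortho to oxygen at the future C4a, and hot THF is chosen because it should keep the concentration of proton donors low.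

Step 9
Reactants: 19 trans-3-methoxy-5,7-bis(methoxymethoxy)-2-[4-(3-methylbut-2-enyloxy)phenyl]chroman-4-one
Product: 21 (2R*,3R*)-3-methoxy-5,7-bis(methoxymethoxy)-2-[4-(3-methylbut-2-enyloxy)phenyl]-3-(phenylselanyl)chroman-4-one (racemic; selenium trans to the C2 aryl group), via lithium enolate 20 (not isolated)
Conditions: LiN(SiMe3)2 (1.1 equiv), THF, −78 °C; PhSeCl (1.05 equiv), −78 °C; cold aq. NH4Cl
Reagents that add atoms: benzeneselenenyl chloride, Cl[Se]c1ccccc1
Why: α-Selenenylation of a ketone enolate: deprotonation at C3 (the only α-hydrogen) at −78 °C should give enolate 20, which is trapped by PhSeCl before it can open by β-elimination of the phenoxide and far faster than the reagent adds to the prenyl alkene; selenium should enter the face away from the C2 aryl group, which places it cis to H2 as the later syn-elimination requires.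

Step 10
Reactants: 21 (2R*,3R*)-3-methoxy-5,7-bis(methoxymethoxy)-2-[4-(3-methylbut-2-enyloxy)phenyl]-3-(phenylselanyl)chroman-4-one
Product: 23 3-methoxy-5,7-bis(methoxymethoxy)-2-[4-(3-methylbut-2-enyloxy)phenyl]-4H-chromen-4-one, via selenoxide 22 (not isolated)
Conditions: mCPBA (1.05 equiv), CH2Cl2, −78 °C; i-Pr2NH (2 equiv), −78 °C → rt
Reagents that add atoms: none
Why: Selenide oxidation is much faster than epoxidation of the trisubstituted alkene at −78 °C, and selenoxide 22 should undergo syn-elimination with the cis H2 on warming to form the C2=C3 bond of the 4-pyranone, while i-Pr2NH traps benzeneselenenic acid before it can add to the prenyl alkene.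

Step 11
Reactants: 23 3-methoxy-5,7-bis(methoxymethoxy)-2-[4-(3-methylbut-2-enyloxy)phenyl]-4H-chromen-4-one
Product: 25 5,7-dihydroxy-3-methoxy-4'-prenyloxyflavone, via bis(trimethylsilyl) ether 24 (not isolated)
Conditions: TMSOTf (4 equiv), 2,2'-bipyridyl (6 equiv), MeCN, 0 °C → rt; then H2O, rt
Reagents that add atoms: none
Why: The silyl triflate–bipyridyl pair converts aryl MOM ethers into aryl silyl ethers (the methoxymethyl unit is carried off on the pyridine nitrogen) and water then hydrolyses the two aryl silyl ethers; no Brønsted acid is present, so the acid-sensitive aryl prenyl ether and the 3-methoxy group should remain.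

**Compound list**

1 | phloroglucinol | Oc1cc(O)cc(O)c1 | starting material
2 | 3,5-bis(methoxymethoxy)phenol | COCOc1cc(O)cc(OCOC)c1 | intermediate
3 | 3,5-bis(methoxymethoxy)phenyl N-isopropylcarbamate | CC(C)NC(=O)Oc1cc(OCOC)cc(OCOC)c1 | intermediate
4 | 3,5-bis(methoxymethoxy)phenyl N-(tert-butyldimethylsilyl)-N-isopropylcarbamate | CC(C)N(C(=O)Oc1cc(OCOC)cc(OCOC)c1)[Si](C)(C)C(C)(C)C | intermediate (not isolated)
5 | 2-lithio derivative of 4 (lithium between the carbamate and a MOM ether) | CC(C)N(C(=O)Oc1cc(OCOC)cc(OCOC)c1[Li])[Si](C)(C)C(C)(C)C | intermediate (not isolated)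
6 | 3,5-bis(methoxymethoxy)-2-(trimethylsilyl)phenyl N-(tert-butyldimethylsilyl)-N-isopropylcarbamate | CC(C)N(C(=O)Oc1cc(OCOC)cc(OCOC)c1[Si](C)(C)C)[Si](C)(C)C(C)(C)C | intermediate (not isolated)
7 | 3,5-bis(methoxymethoxy)-2-(trimethylsilyl)phenyl N-isopropylcarbamate | CC(C)NC(=O)Oc1cc(OCOC)cc(OCOC)c1[Si](C)(C)C | intermediate
8 | 3,5-bis(methoxymethoxy)-2-(trimethylsilyl)phenol (present as its DBU salt) | COCOc1cc(O)c([Si](C)(C)C)c(OCOC)c1 | intermediate (not isolated)
9 | 3,5-bis(methoxymethoxy)-2-(trimethylsilyl)phenyl trifluoromethanesulfonate | COCOc1cc(OCOC)c([Si](C)(C)C)c(OS(=O)(=O)C(F)(F)F)c1 | intermediate (aryne precursor)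
10 | 4-hydroxybenzaldehyde | O=Cc1ccc(O)cc1 | starting material
11 | prenyl bromide (1-bromo-3-methylbut-2-ene) | CC(C)=CCBr | starting material
12 | 4-(3-methylbut-2-enyloxy)benzaldehyde | O=Cc1ccc(OCC=C(C)C)cc1 | intermediate
13 | methyl methoxyacetate | COCC(=O)OC | starting material
14 | methyl 3-hydroxy-2-methoxy-3-[4-(3-methylbut-2-enyloxy)phenyl]propanoate (aldol adduct, diastereomer mixture) | COC(C(=O)OC)C(O)c1ccc(OCC=C(C)C)cc1 | intermediate (not isolated)
15 | methyl (Z)-2-methoxy-3-[4-(3-methylbut-2-enyloxy)phenyl]prop-2-enoate | CO/C(C(=O)OC)=C\c1ccc(OCC=C(C)C)cc1 | intermediate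
16 | (Z)-2-methoxy-3-[4-(3-methylbut-2-enyloxy)phenyl]prop-2-enoic acid | CO/C(C(=O)O)=C\c1ccc(OCC=C(C)C)cc1 | intermediate
17 | 3,5-bis(methoxymethoxy)benzyne | COCOC1=CC(OCOC)=CC#C1 | intermediate (not isolated)
18 | (Z)-1-[2-hydroxy-4,6-bis(methoxymethoxy)phenyl]-2-methoxy-3-[4-(3-methylbut-2-enyloxy)phenyl]prop-2-en-1-one (present as its caesium phenoxide) | CO/C(C(=O)c1c(O)cc(OCOC)cc1OCOC)=C\c1ccc(OCC=C(C)C)cc1 | intermediate (not isolated)
19 | trans-(2R*,3R*)-3-methoxy-5,7-bis(methoxymethoxy)-2-[4-(3-methylbut-2-enyloxy)phenyl]chroman-4-one (racemic) | CC(C)=CCOc1ccc(cc1)[C@@H]1[C@H](C(=O)c2c(OCOC)cc(OCOC)cc2O1)OC | intermediate (key-step product)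
20 | lithium enolate of 19 (racemic) | CC(C)=CCOc1ccc(cc1)[C@@H]1C(OC)=C(O[Li])c2c(OCOC)cc(OCOC)cc2O1 | intermediate (not isolated)
21 | (2R*,3R*)-3-methoxy-5,7-bis(methoxymethoxy)-2-[4-(3-methylbut-2-enyloxy)phenyl]-3-(phenylselanyl)chroman-4-one (racemic; SePh trans to the C2 aryl group) | CC(C)=CCOc1ccc(cc1)[C@@H]1[C@](OC)(C(=O)c2c(OCOC)cc(OCOC)cc2O1)[Se]c1ccccc1 | intermediate
22 | selenoxide of 21 (mixture at selenium) | CC(C)=CCOc1ccc(cc1)[C@@H]1[C@](OC)(C(=O)c2c(OCOC)cc(OCOC)cc2O1)[Se](=O)c1ccccc1 | intermediate (not isolated)
23 | 3-methoxy-5,7-bis(methoxymethoxy)-2-[4-(3-methylbut-2-enyloxy)phenyl]-4H-chromen-4-one | COc1c(-c2ccc(OCC=C(C)C)cc2)oc2cc(OCOC)cc(OCOC)c2c1=O | intermediate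
24 | 3-methoxy-2-[4-(3-methylbut-2-enyloxy)phenyl]-5,7-bis(trimethylsilyloxy)-4H-chromen-4-one | COc1c(-c2ccc(OCC=C(C)C)cc2)oc2cc(O[Si](C)(C)C)cc(O[Si](C)(C)C)c2c1=O | intermediate (not isolated)
25 | 5,7-dihydroxy-3-methoxy-4'-prenyloxyflavone | COc1c(-c2ccc(OCC=C(C)C)cc2)oc2cc(O)cc(O)c2c1=O | target

**Step count**

Total: 11 steps. Longest linear sequence: 8 steps (1, 2, 3, 4, 8, 9, 10, 11).

**Steps most likely to fail**

Step 8. Several things may go wrong:
- the aryl anion formed after carboxylate addition may be protonated before it reaches the acyl carbon, giving plain O-arylation without insertion;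
- the carboxylate may add to the aryne carbon next to the MOM-oxy group;
- the aryne may be consumed by the product phenoxide or by an ene reaction at the prenyl group;
- the oxa-Michael closure onto the electron-rich α-methoxy enone may stop at the open ketone.

The fallback is the classical acylation/condensation route to the same flavanone. It sets out from 1. A Hoesch reaction with methoxyacetonitrile (ZnCl2, HCl, Et2O, 0 °C) would give 2-methoxy-1-(2,4,6-trihydroxyphenyl)ethaniminium chloride F1, which hot water would hydrolyse to 2-methoxy-1-(2,4,6-trihydroxyphenyl)ethanone F2. MOMCl (2.2 equiv) and i-Pr2NEt would protect the 4-hydroxyl and one ortho hydroxyl, the other being held by its hydrogen bond to the carbonyl, to give 1-[2-hydroxy-4,6-bis(methoxymethoxy)phenyl]-2-methoxyethanone F3. Claisen–Schmidt condensation of F3 with aldehyde 12 (KOH, EtOH, rt) would give chalcone 18, and NaOAc in refluxing EtOH would close it to 19, where the route is rejoined before step 9.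

Step 9. The enolate may open ring C by β-elimination of the phenoxide, C–Se bond formation at the fully substituted enolate carbon may be slow, selenium may be delivered to the face cis to the aryl group (which would leave no syn hydrogen for step 10), or PhSeCl may add to the prenyl alkene.

The fallback is a Saegusa–Ito dehydrogenation, which needs neither a C–Se bond nor a fixed face. It sets out from 19. Addition of LiN(SiMe3)2 to a mixture of 19 and TMSCl in THF at −78 °C (internal quench) would give the trimethylsilyl enol ether of 19 F4. Pd(OAc)2 (1.1 equiv) in MeCN at rt would then give the flavone by β-hydride elimination of H2 from a palladium enolate that can reach C3 from either face. The route is rejoined at 23, bypassing step 10.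

Step 3. Lithiation may compete at C4 between the two MOM ethers, the silyl triflate may attack a MOM acetal instead of the carbamate nitrogen, or the carbamoyl group may migrate to carbon (anionic ortho-Fries shift) on warming.

The fallback replaces directed metalation by halogen–metal exchange with a retro-Brook shift. It sets out from 2. Amine-mediated ortho-bromination (NBS, i-Pr2NH cat., CH2Cl2, 0 °C) should give 2-bromo-3,5-bis(methoxymethoxy)phenol F5. HN(SiMe3)2 in refluxing THF would give [2-bromo-3,5-bis(methoxymethoxy)phenoxy]trimethylsilane F6. n-BuLi in THF at −78 °C would effect bromine–lithium exchange and 1,3 O→C silyl migration to the lithium salt of 8, and Tf2O at −78 °C would give 9, where the route is rejoined (steps 2 to 4 bypassed).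

**Further compounds**

F1 | step 8 | 2-methoxy-1-(2,4,6-trihydroxyphenyl)ethaniminium chloride | COCC(=[NH2+])c1c(O)cc(O)cc1O.[Cl-]
F2 | step 8 | 2-methoxy-1-(2,4,6-trihydroxyphenyl)ethanone | COCC(=O)c1c(O)cc(O)cc1O
F3 | step 8 | 1-[2-hydroxy-4,6-bis(methoxymethoxy)phenyl]-2-methoxyethanone | COCC(=O)c1c(O)cc(OCOC)cc1OCOC
F4 | step 9 | trimethylsilyl enol ether of 19, 3-methoxy-5,7-bis(methoxymethoxy)-2-[4-(3-methylbut-2-enyloxy)phenyl]-4-(trimethylsilyloxy)-2H-chromene (racemic) | CC(C)=CCOc1ccc(cc1)[C@@H]1C(OC)=C(O[Si](C)(C)C)c2c(OCOC)cc(OCOC)cc2O1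
F5 | step 3 | 2-bromo-3,5-bis(methoxymethoxy)phenol | COCOc1cc(O)c(Br)c(OCOC)c1
F6 | step 3 | [2-bromo-3,5-bis(methoxymethoxy)phenoxy]trimethylsilane | COCOc1cc(O[Si](C)(C)C)c(Br)c(OCOC)c1
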